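**Retrosynthetic overview**
- The target is a 3',8''-biflavone. Unit 1 is the 5-hydroxy-7-methoxy-6-methylflavone half and unit 2 the apigenin half; C3' of ring B of unit 1 is bonded to C8 of ring A of unit 2.
- The strategy rests on ring A of unit 2: a phloroglucinol ring whose C8, flanked by the oxygen-bearing C7 and C8a, carries ring B of unit 1. The crowded C3'–C8 biaryl bond is therefore brought in as the unhindered ArCH2–C6 bond of a 6-benzyl-4-methoxy-2-pyrone, and ring A is made from that pyrone by methoxide opening and Claisen reclosure (new bond: C8 to one of its oxygenated neighbours).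
- Disconnections, backwards: ether cleavage; ring C of unit 1 by Baker–Venkataraman chemistry between a ring-B carboxylic acid (from the aryl bromide by carbonylation) and an acetophenone from 2,6-dimethoxytoluene; ring C of unit 2 by enolate aroylation and cyclodehydration; ring A of unit 2 from the pyrone; the pyrone from an arylacetic acid and the acetoacetate dianion.
- Order of ring formation: 2-pyrone (sacrificed), ring A of unit 2, ring C of unit 2, ring C of unit 1; both rings B and ring A of unit 1 are bought as arenes.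

Key step: step 6

Remark: the target has no stereocentre and its C3'–C8'' axis is written without a descriptor, so the axis is taken as not configurationally fixed and no stereocontrol is planned.

**Route**

Step 1
Reactants: 1 2-hydroxyphenylacetic acid
Product: 2 2-(5-bromo-2-hydroxyphenyl)acetic acid
Conditions: Br2 (1.0 equiv), AcOH, 15 °C to rt
Reagents that add atoms: bromine, BrBr
Why: Electrophilic aromatic bromination of a phenol goes para to the hydroxyl when that position is free, and one equivalent of bromine in acetic acid should stop at the monobromide.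

Step 2
Reactants: 2 2-(5-bromo-2-hydroxyphenyl)acetic acid
Product: 4 2-(2-benzyloxy-5-bromophenyl)acetic acid, via benzyl ester 3 (not isolated)
Conditions: BnBr (2.3 equiv), K2CO3, DMF, 60 °C; then NaOH, MeOH–H2O, 60 °C; aq HCl
Reagents that add atoms: benzyl bromide, BrCc1ccccc1; sodium hydroxide, [Na+].[OH-]
Why: Williamson alkylation benzylates both the phenoxide and the carboxylate, and saponification then cleaves only the benzyl ester, leaving the aryl benzyl ether.

Step 3
Reactants: 4 2-(2-benzyloxy-5-bromophenyl)acetic acid; 5 methyl acetoacetate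
Product: 8 methyl 6-(2-benzyloxy-5-bromophenyl)-3,5-dioxohexanoate, via acyl imidazole 6 (not isolated), via methyl acetoacetate dianion 7 (not isolated)
Conditions: 4, 1,1'-carbonyldiimidazole, THF, rt; added to 7 (from 5 and LiN(iPr)2, 2.1 equiv per 5, THF, 0 °C; 2.5 equiv of 7), −78 to 0 °C; aq HCl
Reagents that add atoms: none
Why: The terminal carbon of the acetoacetate dianion is its most nucleophilic site and is acylated by the acyl imidazole (Huckin–Weiler-type dianion acylation); the amide base avoids any alkyllithium that could exchange with the aryl bromide, and excess dianion absorbs the acidic product.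

Step 4
Reactants: 8 methyl 6-(2-benzyloxy-5-bromophenyl)-3,5-dioxohexanoate
Product: 9 6-[(2-benzyloxy-5-bromophenyl)methyl]-4-hydroxy-2H-pyran-2-one
Conditions: DBU (1.5 equiv), toluene, rt to 60 °C; aq HCl
Reagents that add atoms: none
Why: DBU enolises the 5-ketone and the enol oxygen attacks the methyl ester in a 6-exo-trig lactonisation, driven by formation of the acidic 4-hydroxy-2-pyrone (base-induced cyclisation of a 3,5-dioxo ester).

Step 5
Reactants: 9 6-[(2-benzyloxy-5-bromophenyl)methyl]-4-hydroxy-2H-pyran-2-one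
Product: 10 6-[(2-benzyloxy-5-bromophenyl)methyl]-4-methoxy-2H-pyran-2-one
Conditions: Me2SO4, K2CO3, acetone, reflux
Reagents that add atoms: dimethyl sulfate, COS(=O)(=O)OC
Why: O-Methylation of the 4-hydroxy-2-pyrone anion with a hard electrophile in acetone gives the 4-methoxy-2-pyrone and not the 2-methoxy-4-pyrone, as with triacetic acid lactone, and K2CO3 is too weak to alkylate the benzylic CH2.

Step 6
Reactants: 10 6-[(2-benzyloxy-5-bromophenyl)methyl]-4-methoxy-2H-pyran-2-one
Product: 12 2-(2-benzyloxy-5-bromophenyl)-5-methoxybenzene-1,3-diol, via open-chain keto ester 11 (not isolated)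
Conditions: NaOMe (5 equiv), MeOH, reflux, argon; then aq HCl, 0 °C
Reagents that add atoms: none
Why: Methoxide adds to the lactone carbonyl of 10 and opens it to the enolate of keto ester 11, in which the former ring double bond (now 2E) keeps the ester and the benzyl ketone arm on the same side; proton exchange in methanol gives the enolate at the benzylic carbon, which attacks the ester carbonyl and expels methoxide. The closest known reaction types are the alkoxide-induced Claisen-mode closure of 6-(2-oxoalkyl)-4-methoxy-2-pyrones to acylphloroglucinol monomethyl ethers and the Dieckmann closure of 5-oxo-6-arylhexanoates to 2-arylcyclohexane-1,3-diones. The one ring formed, ring A of unit 2, closes in a 6-(enolendo)-exo-trig mode, and tautomerisation of the 2-aryl-5-methoxycyclohexenedione to the resorcinolate makes the step irreversible. No stereocentre is formed. The selectivity needed is C-acylation by the benzylic carbon in preference to return to the pyrone: the methyl enol ether removes the acidic 4-hydroxypyrone form and leaves no aldol mode open, the aryl group acidifies the attacking CH2, and the aromatic sink drains the equilibrium. The product is symmetric, so it does not matter which of the two oxygen-bearing carbons next to C8 is the newly bonded one.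

Step 7
Reactants: 12 2-(2-benzyloxy-5-bromophenyl)-5-methoxybenzene-1,3-diol
Product: 14 1-[3-(2-benzyloxy-5-bromophenyl)-2,4-dihydroxy-6-methoxyphenyl]ethanone, via ketiminium chloride 13 (not isolated)
Conditions: MeCN, ZnCl2, HCl (g), Et2O, 0 °C; then H2O, 90 °C
Reagents that add atoms: acetonitrile, CC#N; water, O
Why: In this Houben–Hoesch acylation the nitrilium species attacks one of the two free ring positions, which are equivalent by symmetry and each ortho and para to a hydroxyl, and hydrolysis of the ketiminium salt gives the ketone; aryl benzyl and methyl ethers are known to tolerate these conditions.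

Step 8
Reactants: 14 1-[3-(2-benzyloxy-5-bromophenyl)-2,4-dihydroxy-6-methoxyphenyl]ethanone
Product: 15 1-[4-benzyloxy-3-(2-benzyloxy-5-bromophenyl)-2-hydroxy-6-methoxyphenyl]ethanone
Conditions: BnBr (1.1 equiv), K2CO3, acetone, reflux
Reagents that add atoms: benzyl bromide, BrCc1ccccc1
Why: The hydroxyl ortho to the acetyl group is tied up in a hydrogen bond to the carbonyl and is flanked on both sides, so one equivalent of BnBr should alkylate the unchelated hydroxyl para to the acetyl group (selective Williamson etherification).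

Step 9
Reactants: 16 4-(benzyloxy)benzoic acid
Product: 17 4-(benzyloxy)benzoyl chloride
Conditions: (COCl)2, DMF (cat.), CH2Cl2, 0 °C to rt
Reagents that add atoms: oxalyl chloride, O=C(Cl)C(Cl)=O
Why: Standard acid chloride formation through the chloroiminium catalyst generated from DMF and oxalyl chloride.

Step 10
Reactants: 15 1-[4-benzyloxy-3-(2-benzyloxy-5-bromophenyl)-2-hydroxy-6-methoxyphenyl]ethanone; 17 4-(benzyloxy)benzoyl chloride
Product: 18 1-[4-benzyloxy-3-(2-benzyloxy-5-bromophenyl)-2-hydroxy-6-methoxyphenyl]-3-[4-(benzyloxy)phenyl]propane-1,3-dione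
Conditions: 15, LiN(SiMe3)2 (3.5 equiv), THF, −78 to −10 °C; then 17, −78 °C to rt; aq HCl
Reagents that add atoms: none
Why: Claisen-type C-aroylation of the lithium phenoxide–enolate dianion of an ortho-hydroxyacetophenone is the one-flask form of the Baker–Venkataraman sequence and avoids having to esterify the hindered, chelated phenol.

Step 11
Reactants: 18 1-[4-benzyloxy-3-(2-benzyloxy-5-bromophenyl)-2-hydroxy-6-methoxyphenyl]-3-[4-(benzyloxy)phenyl]propane-1,3-dione
Product: 19 7-benzyloxy-8-(2-benzyloxy-5-bromophenyl)-2-[4-(benzyloxy)phenyl]-5-methoxy-4H-chromen-4-one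
Conditions: TsOH·H2O (0.2 equiv), toluene, 90 °C
Reagents that add atoms: none
Why: Acid-catalysed cyclodehydration of an ortho-hydroxyaryl 1,3-diketone, in which the phenol adds to the aroyl carbonyl and water is lost, closes ring C of unit 2, and the mild sulfonic acid should spare the benzyl ethers.

Step 12
Reactants: 19 7-benzyloxy-8-(2-benzyloxy-5-bromophenyl)-2-[4-(benzyloxy)phenyl]-5-methoxy-4H-chromen-4-one
Product: 20 4-benzyloxy-3-{7-benzyloxy-2-[4-(benzyloxy)phenyl]-5-methoxy-4-oxo-4H-chromen-8-yl}benzoic acid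
Conditions: Pd(OAc)2 (5 mol%), Xantphos, CO (1 atm), Et3N, H2O, 1,4-dioxane, 90 °C; aq HCl
Reagents that add atoms: carbon monoxide, [C-]#[O+]; water, O
Why: In this palladium-catalysed hydroxycarbonylation, zerovalent palladium inserts into the aryl–bromine bond, CO inserts and water cleaves the acylpalladium species; the wide-bite-angle ligand allows one atmosphere of CO and nothing else in 19 should react.

Step 13
Reactants: 21 2,6-dimethoxytoluene
Product: 23 3,5-dimethoxy-4-methylphenol, via aryl pinacol boronate 22 (not isolated)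
Conditions: [Ir(OMe)(cod)]2 (1 mol%), 4,4'-di-tert-butyl-2,2'-bipyridine, B2pin2, THF, 80 °C; then KHSO5 (as its triple salt 2KHSO5·KHSO4·K2SO4), acetone–H2O, rt
Reagents that add atoms: potassium peroxymonosulfate, [K+].[O-]S(=O)(=O)OO
Why: Iridium-catalysed C–H borylation is sterically controlled and takes the only C–H bond without an ortho substituent, the one para to the methyl group, and the boronate is oxidised to the phenol in the same flask (one-flask borylation–oxidation).

Step 14
Reactants: 23 3,5-dimethoxy-4-methylphenol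
Product: 24 1-(6-hydroxy-2,4-dimethoxy-3-methylphenyl)ethanone
Conditions: Ac2O, BF3·OEt2, 80 °C; then aq MeOH, 60 °C
Reagents that add atoms: acetic anhydride, CC(=O)OC(C)=O
Why: Friedel–Crafts acetylation (through the O-acetate and a Fries-type shift) is driven by the difluoroboron chelate of the ortho-hydroxy ketone, and the two open ring positions are equivalent, each ortho to the hydroxyl, so only one regioisomer can form.

Step 15
Reactants: 20 4-benzyloxy-3-{7-benzyloxy-2-[4-(benzyloxy)phenyl]-5-methoxy-4-oxo-4H-chromen-8-yl}benzoic acid; 24 1-(6-hydroxy-2,4-dimethoxy-3-methylphenyl)ethanone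
Product: 25 2-acetyl-3,5-dimethoxy-4-methylphenyl 4-benzyloxy-3-{7-benzyloxy-2-[4-(benzyloxy)phenyl]-5-methoxy-4-oxo-4H-chromen-8-yl}benzoate
Conditions: EDC·HCl, DMAP, CH2Cl2, rt
Reagents that add atoms: none
Why: Steglich esterification; the chelated phenol of a 2-hydroxy-4,6-dialkoxyacetophenone with one free ortho position is acylated routinely under carbodiimide–DMAP activation.

Step 16
Reactants: 25 2-acetyl-3,5-dimethoxy-4-methylphenyl 4-benzyloxy-3-{7-benzyloxy-2-[4-(benzyloxy)phenyl]-5-methoxy-4-oxo-4H-chromen-8-yl}benzoate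
Product: 26 1-(4-benzyloxy-3-{7-benzyloxy-2-[4-(benzyloxy)phenyl]-5-methoxy-4-oxo-4H-chromen-8-yl}phenyl)-3-(6-hydroxy-2,4-dimethoxy-3-methylphenyl)propane-1,3-dione
Conditions: KOtBu (2.5 equiv), THF, 0 °C to rt; aq HCl
Reagents that add atoms: none
Why: Baker–Venkataraman rearrangement: the methyl ketone enolate attacks the neighbouring aryl ester through a six-membered transition state and the aroyl group moves from oxygen to carbon, giving the stabilised diketone enolate and phenoxide.

Step 17
Reactants: 26 1-(4-benzyloxy-3-{7-benzyloxy-2-[4-(benzyloxy)phenyl]-5-methoxy-4-oxo-4H-chromen-8-yl}phenyl)-3-(6-hydroxy-2,4-dimethoxy-3-methylphenyl)propane-1,3-dione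
Product: 27 2-(4-benzyloxy-3-{7-benzyloxy-2-[4-(benzyloxy)phenyl]-5-methoxy-4-oxo-4H-chromen-8-yl}phenyl)-5,7-dimethoxy-6-methyl-4H-chromen-4-one
Conditions: TsOH·H2O (0.2 equiv), toluene, 90 °C
Reagents that add atoms: none
Why: Acid-catalysed cyclodehydration as in step 11 closes ring C of unit 1, and because the only free hydroxyl is the one that carried the ester, the C-methyl group must end at C6 and not at C8.

Step 18
Reactants: 27 2-(4-benzyloxy-3-{7-benzyloxy-2-[4-(benzyloxy)phenyl]-5-methoxy-4-oxo-4H-chromen-8-yl}phenyl)-5,7-dimethoxy-6-methyl-4H-chromen-4-one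
Product: 28 5-hydroxy-2-{4-hydroxy-3-[5,7-dihydroxy-2-(4-hydroxyphenyl)-4-oxo-4H-chromen-8-yl]phenyl}-7-methoxy-6-methyl-4H-chromen-4-one (CNP0113589.0)
Conditions: BCl3 (15 equiv), pentamethylbenzene, CH2Cl2, −78 to 0 °C; then H2O
Reagents that add atoms: none
Why: BCl3 cleaves aryl benzyl ethers at low temperature and, through chelation to the C4 carbonyls, the two peri (C5) methyl ethers, whereas the unchelated 7-methoxy group of unit 1 should stay; pentamethylbenzene traps the benzyl cations (Lewis-acid ether cleavage).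

**Compound list**

1 | 2-hydroxyphenylacetic acid | OC(=O)Cc1ccccc1O | starting material
2 | 2-(5-bromo-2-hydroxyphenyl)acetic acid | OC(=O)Cc1cc(Br)ccc1O | intermediate
3 | benzyl 2-(2-benzyloxy-5-bromophenyl)acetate | O=C(Cc1cc(Br)ccc1OCc1ccccc1)OCc1ccccc1 | intermediate
4 | 2-(2-benzyloxy-5-bromophenyl)acetic acid | OC(=O)Cc1cc(Br)ccc1OCc1ccccc1 | intermediate
5 | methyl acetoacetate | COC(=O)CC(C)=O | starting material
6 | 1-[2-(2-benzyloxy-5-bromophenyl)acetyl]imidazole | O=C(Cc1cc(Br)ccc1OCc1ccccc1)n1ccnc1 | intermediate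
7 | dilithium dianion of methyl acetoacetate | [Li+].[Li+].[CH2-]C(=O)[CH-]C(=O)OC | intermediate
8 | methyl 6-(2-benzyloxy-5-bromophenyl)-3,5-dioxohexanoate | COC(=O)CC(=O)CC(=O)Cc1cc(Br)ccc1OCc1ccccc1 | intermediate
9 | 6-[(2-benzyloxy-5-bromophenyl)methyl]-4-hydroxy-2H-pyran-2-one | O=C1C=C(O)C=C(Cc2cc(Br)ccc2OCc2ccccc2)O1 | intermediate
10 | 6-[(2-benzyloxy-5-bromophenyl)methyl]-4-methoxy-2H-pyran-2-one | COC1=CC(=O)OC(Cc2cc(Br)ccc2OCc2ccccc2)=C1 | intermediate
11 | methyl (2E)-6-(2-benzyloxy-5-bromophenyl)-3-methoxy-5-oxohex-2-enoate (present as its sodium enolate) | COC(=O)/C=C(/OC)CC(=O)Cc1cc(Br)ccc1OCc1ccccc1 | intermediate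
12 | 2-(2-benzyloxy-5-bromophenyl)-5-methoxybenzene-1,3-diol | COc1cc(O)c(-c2cc(Br)ccc2OCc2ccccc2)c(O)c1 | intermediate
13 | 1-[3-(2-benzyloxy-5-bromophenyl)-2,4-dihydroxy-6-methoxyphenyl]ethan-1-iminium chloride | CC(=[NH2+])c1c(O)c(-c2cc(Br)ccc2OCc2ccccc2)c(O)cc1OC.[Cl-] | intermediate
14 | 1-[3-(2-benzyloxy-5-bromophenyl)-2,4-dihydroxy-6-methoxyphenyl]ethanone | CC(=O)c1c(O)c(-c2cc(Br)ccc2OCc2ccccc2)c(O)cc1OC | intermediate
15 | 1-[4-benzyloxy-3-(2-benzyloxy-5-bromophenyl)-2-hydroxy-6-methoxyphenyl]ethanone | CC(=O)c1c(O)c(-c2cc(Br)ccc2OCc2ccccc2)c(OCc2ccccc2)cc1OC | intermediate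
16 | 4-(benzyloxy)benzoic acid | OC(=O)c1ccc(OCc2ccccc2)cc1 | starting material
17 | 4-(benzyloxy)benzoyl chloride | ClC(=O)c1ccc(OCc2ccccc2)cc1 | intermediate
18 | 1-[4-benzyloxy-3-(2-benzyloxy-5-bromophenyl)-2-hydroxy-6-methoxyphenyl]-3-[4-(benzyloxy)phenyl]propane-1,3-dione | O=C(CC(=O)c1ccc(OCc2ccccc2)cc1)c1c(O)c(-c2cc(Br)ccc2OCc2ccccc2)c(OCc2ccccc2)cc1OC | intermediate
19 | 7-benzyloxy-8-(2-benzyloxy-5-bromophenyl)-2-[4-(benzyloxy)phenyl]-5-methoxy-4H-chromen-4-one | COc1cc(OCc2ccccc2)c(-c2cc(Br)ccc2OCc2ccccc2)c2oc(-c3ccc(OCc4ccccc4)cc3)cc(=O)c12 | intermediate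
20 | 4-benzyloxy-3-{7-benzyloxy-2-[4-(benzyloxy)phenyl]-5-methoxy-4-oxo-4H-chromen-8-yl}benzoic acid | COc1cc(OCc2ccccc2)c(-c2cc(C(=O)O)ccc2OCc2ccccc2)c2oc(-c3ccc(OCc4ccccc4)cc3)cc(=O)c12 | intermediate
21 | 2,6-dimethoxytoluene | COc1cccc(OC)c1C | starting material
22 | 2-(3,5-dimethoxy-4-methylphenyl)-4,4,5,5-tetramethyl-1,3,2-dioxaborolane | COc1cc(B2OC(C)(C)C(C)(C)O2)cc(OC)c1C | intermediate
23 | 3,5-dimethoxy-4-methylphenol | COc1cc(O)cc(OC)c1C | intermediate
24 | 1-(6-hydroxy-2,4-dimethoxy-3-methylphenyl)ethanone | CC(=O)c1c(O)cc(OC)c(C)c1OC | intermediate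
25 | 2-acetyl-3,5-dimethoxy-4-methylphenyl 4-benzyloxy-3-{7-benzyloxy-2-[4-(benzyloxy)phenyl]-5-methoxy-4-oxo-4H-chromen-8-yl}benzoate | CC(=O)c1c(OC(=O)c2ccc(OCc3ccccc3)c(-c3c(OCc4ccccc4)cc(OC)c4c(=O)cc(-c5ccc(OCc6ccccc6)cc5)oc34)c2)cc(OC)c(C)c1OC | intermediate
26 | 1-(4-benzyloxy-3-{7-benzyloxy-2-[4-(benzyloxy)phenyl]-5-methoxy-4-oxo-4H-chromen-8-yl}phenyl)-3-(6-hydroxy-2,4-dimethoxy-3-methylphenyl)propane-1,3-dione | COc1cc(O)c(C(=O)CC(=O)c2ccc(OCc3ccccc3)c(-c3c(OCc4ccccc4)cc(OC)c4c(=O)cc(-c5ccc(OCc6ccccc6)cc5)oc34)c2)c(OC)c1C | intermediate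
27 | 2-(4-benzyloxy-3-{7-benzyloxy-2-[4-(benzyloxy)phenyl]-5-methoxy-4-oxo-4H-chromen-8-yl}phenyl)-5,7-dimethoxy-6-methyl-4H-chromen-4-one | COc1cc2oc(-c3ccc(OCc4ccccc4)c(-c4c(OCc5ccccc5)cc(OC)c5c(=O)cc(-c6ccc(OCc7ccccc7)cc6)oc45)c3)cc(=O)c2c(OC)c1C | intermediate
28 | 5-hydroxy-2-{4-hydroxy-3-[5,7-dihydroxy-2-(4-hydroxyphenyl)-4-oxo-4H-chromen-8-yl]phenyl}-7-methoxy-6-methyl-4H-chromen-4-one | COc1cc2oc(-c3ccc(O)c(-c4c(O)cc(O)c5c(=O)cc(-c6ccc(O)cc6)oc45)c3)cc(=O)c2c(O)c1C | target

**Step count**
Total: 18 steps. Longest linear sequence: 15 steps (steps 1–8, 10–12 and 15–18, from 2-hydroxyphenylacetic acid). Step 9 and steps 13–14 are side branches.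

**Steps most likely to fail**

Step 6. After methoxide opens the lactone, the chain may rest as its conjugated dienolate, in which the ester is deactivated. It would then return to the pyrone on acidification, or be cut by retro-Claisen attack of methoxide at the benzyl ketone, so that ring A never closes. The fallback gives up the ring synthesis and makes the biaryl bond by cross-coupling on a finished unit 2. It sets out from acid chloride 17 and comes back at acid 20. Purchased 1-(2,4-dihydroxy-6-methoxyphenyl)ethanone is benzylated at its unchelated hydroxyl (BnBr, K2CO3, acetone) to 1-(4-benzyloxy-2-hydroxy-6-methoxyphenyl)ethanone F1. Its dianion (LiN(SiMe3)2, THF, −78 °C) is aroylated with 17 to 1-(4-benzyloxy-2-hydroxy-6-methoxyphenyl)-3-[4-(benzyloxy)phenyl]propane-1,3-dione F2, which TsOH·H2O in toluene closes to 7-benzyloxy-2-[4-(benzyloxy)phenyl]-5-methoxy-4H-chromen-4-one F3. Iodination with I2 and CF3CO2Ag in CH2Cl2, which 5,7-dialkoxyflavones take at C8, should give 7-benzyloxy-2-[4-(benzyloxy)phenyl]-8-iodo-5-methoxy-4H-chromen-4-one F4. The coupling partner is 4-benzyloxy-3-(4,4,5,5-tetramethyl-1,3,2-dioxaborolan-2-yl)benzaldehyde F5, made from purchased 4-benzyloxy-3-bromobenzaldehyde by Miyaura borylation (B2pin2, KOAc, [1,1'-bis(diphenylphosphino)ferrocene]PdCl2, dioxane). Suzuki–Miyaura coupling of F4 with F5 (Pd(OAc)2, SPhos, K3PO4, toluene–H2O, 90 °C) gives 4-benzyloxy-3-{7-benzyloxy-2-[4-(benzyloxy)phenyl]-5-methoxy-4-oxo-4H-chromen-8-yl}benzaldehyde F6. Pinnick oxidation of F6 (NaClO2, NaH2PO4, 2-methyl-2-butene, tBuOH–H2O) gives 20.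

Step 18. Five ether cleavages must be completed in one operation. One of the two peri-methoxy groups may be cleaved incompletely, the cleavage may run on to the 7-methoxy group of unit 1, or benzyl cations may re-attack the electron-rich rings. The fallback separates the two kinds of cleavage; it sets out from 27 and comes back at 28. Hydrogenolysis (H2, Pd on carbon, THF–MeOH, rt) removes the three benzyl groups and gives 2-{4-hydroxy-3-[7-hydroxy-2-(4-hydroxyphenyl)-5-methoxy-4-oxo-4H-chromen-8-yl]phenyl}-5,7-dimethoxy-6-methyl-4H-chromen-4-one F7. Chelation-directed demethylation of the two C5 methoxy groups with AlCl3 in MeCN at 60 °C then gives 28.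

Step 3. The strongly basic dianion may take a proton from the acidic benzylic CH2 of the acyl imidazole, so that the acyl donor is enolised instead of attacked, and O-acylation may compete. The fallback uses a neutral carbon nucleophile; it sets out from acid 4 and comes back at 8. Acid 4 is converted with (COCl)2 and catalytic DMF into 2-(2-benzyloxy-5-bromophenyl)acetyl chloride F8. F8 acylates the terminal carbon of commercially supplied 1-methoxy-1,3-bis(trimethylsilyloxy)buta-1,3-diene in CH2Cl2 at −78 °C to rt without any base, and aqueous work-up gives 8.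

**Further compounds**

F1 | step 6 | 1-(4-benzyloxy-2-hydroxy-6-methoxyphenyl)ethanone | CC(=O)c1c(O)cc(OCc2ccccc2)cc1OC
F2 | step 6 | 1-(4-benzyloxy-2-hydroxy-6-methoxyphenyl)-3-[4-(benzyloxy)phenyl]propane-1,3-dione | O=C(CC(=O)c1ccc(OCc2ccccc2)cc1)c1c(O)cc(OCc2ccccc2)cc1OC
F3 | step 6 | 7-benzyloxy-2-[4-(benzyloxy)phenyl]-5-methoxy-4H-chromen-4-one | COc1cc(OCc2ccccc2)cc2oc(-c3ccc(OCc4ccccc4)cc3)cc(=O)c12
F4 | step 6 | 7-benzyloxy-2-[4-(benzyloxy)phenyl]-8-iodo-5-methoxy-4H-chromen-4-one | COc1cc(OCc2ccccc2)c(I)c2oc(-c3ccc(OCc4ccccc4)cc3)cc(=O)c12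
F5 | step 6 | 4-benzyloxy-3-(4,4,5,5-tetramethyl-1,3,2-dioxaborolan-2-yl)benzaldehyde | O=Cc1ccc(OCc2ccccc2)c(B2OC(C)(C)C(C)(C)O2)c1
F6 | step 6 | 4-benzyloxy-3-{7-benzyloxy-2-[4-(benzyloxy)phenyl]-5-methoxy-4-oxo-4H-chromen-8-yl}benzaldehyde | COc1cc(OCc2ccccc2)c(-c2cc(C=O)ccc2OCc2ccccc2)c2oc(-c3ccc(OCc4ccccc4)cc3)cc(=O)c12
F7 | step 18 | 2-{4-hydroxy-3-[7-hydroxy-2-(4-hydroxyphenyl)-5-methoxy-4-oxo-4H-chromen-8-yl]phenyl}-5,7-dimethoxy-6-methyl-4H-chromen-4-one | COc1cc2oc(-c3ccc(O)c(-c4c(O)cc(OC)c5c(=O)cc(-c6ccc(O)cc6)oc45)c3)cc(=O)c2c(OC)c1C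
F8 | step 3 | 2-(2-benzyloxy-5-bromophenyl)acetyl chloride | O=C(Cl)Cc1cc(Br)ccc1OCc1ccccc1
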